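Leftover substrate is the clue: the red run holds near 46.5% reacted, which leaves 53.5% unused, so you look at the partner.

| flask | left-handed substrate | right-handed substrate | partner | free catalyst | remark | time |
|---|---|---|---|---|---|---|
| violet | 0.25 M | 0.25 M | 0.55 M | 2 mM | run made earlier |  |
| red | 0.38 M | 0.38 M | 0.55 M | 2 mM | run made earlier |  |
| blue | 0.50 M | 0.50 M | 0.55 M | 1 mM | run made earlier |  |
| flask | 0.50 M | 0.50 M | 0.550 M | 2.0 mM |  | 20 min |

| run | time / min | left-handed product / % | right-handed product / % |
|---|---|---|---|
| violet | 3.00 | 30 | 41 |
| violet | 8.00 | 30 | 42 |
| violet | 15.0 | 31 | 42 |
| violet | 25.0 | 33 | 40 |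
| red | 2.00 | 16 | 29 |
| red | 4.00 | 20 | 28 |
| red | 10.0 | 19 | 26 |
| red | 25.0 | 20 | 28 |
| blue | 6.00 | 14 | 13 |
| blue | 12.0 | 10 | 22 |
| blue | 20.0 | 13 | 19 |
| blue | 25.0 | 13 | 15 |

(standard deviation of a reading: 2 percentage points)

- free catalyst is single-handed; left-handed substrate and right-handed substrate are mirror images of each other, charged as a racemate, each of them at the stated concentration
- an excess is the difference of the two amounts in percent of their sum
- an excess is below zero if the other one leads

- excess of left-handed product over right-handed product in the product at 2.0 min
- excess of left-handed product over right-handed product in the product at 20 min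
- part of the left-handed substrate and right-handed substrate charged together that has reacted at 20 min

1. Take one partner per product. In the red run, the product then equals 64.3% of the partner charge.

2. The violet run, with less substrate and the same catalyst, gives about the same, 65.7%. Their mean, 65.0%, a reading with the scatter of these runs, is the partner yield, the part of the charged partner that ends as product at this catalyst charge and this partner charge.

3. The blue run, with half that catalyst and also more substrate than the violet and red runs, reads lower, 54.1%.

4. First extreme for this flask: every partner becomes product, and 55.0% of the substrate reacts.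

5. Second extreme: this flask keeps the blue yield, and 29.8% reacts.

6. This flask has the catalyst of the violet and red runs, so I commit to their yield: 35.7% reacted, between the extremes. The red readings already hold at 2.00 min, so I expect the early and late excess of this flask to match.

The forecast says −20%, −19% and 42%, on the view that “the reaction stops early, apparently through catalyst death rather than equilibrium”. Its conversion stands above mine.

The flask gives −19.3%, −19.3% and 36.9%.

    free catalyst + left-handed substrate ⇌ catalyst intermediate A (K = 4.70 M⁻¹, k = 250 M⁻¹ s⁻¹)
    2 partner → homo dimer (k = 0.210 M⁻¹ s⁻¹)
    partner + catalyst intermediate A → free catalyst + left-handed product (k = 290 M⁻¹ s⁻¹)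
    free catalyst ⇌ dormant form (K = 0.690, k = 0.0390 s⁻¹)
    partner → decomposition product (k = 1.10 × 10⁻⁴ s⁻¹)
    partner + catalyst intermediate B → free catalyst + right-handed product (k = 92.0 M⁻¹ s⁻¹)
    free catalyst + right-handed substrate ⇌ catalyst intermediate B (K = 13.0 M⁻¹, k = 3700 M⁻¹ s⁻¹)

In this flask the partner yield comes to 67.1%, and partner, the limiting reagent, stands at 0% of its charge at 20.0 min, against 70% of the left-handed substrate. Now take the neighbouring flask, the same but with 0.22 M of partner. Its ceiling is 22.0%, and the carried yield gives 14.3% reacted. It actually reaches 18.6%, with partner at 0% of its charge, so its partner yield stands above the carried one, at 84.5%.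

(The readings were generated by integration with constants of no real substance; scatter was added.)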